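## Analysis of the target

The target is a 2'-hydroxychalcone. Ring A (C1'–C6') carries the enone carbonyl on C1', free hydroxyls on C2' and C4', a methoxy group on C6' and a ten-carbon lavandulyl chain on C3'; ring B is a 2,4-dihydroxyphenyl group joined through an (E)-configured Cα=Cβ bond. The chain reads C1''H2–C2''H(isopropenyl)–CH2–CH=C(CH3)2, and C2'' is the only stereocentre; with the CIP order isopropenyl > benzylic CH2 > prenyl CH2 > H it is (S). This centre is tertiary, all-carbon and remote from every heteroatom, and its three carbon substituents are of similar size, so no functional group of the final structure can be used to set it. The sensitive elements are the four free phenols on two electron-rich rings, the enone next to the C2' hydroxyl (conjugate closure to a flavanone), the two alkenes within reach of the C2' and C4' hydroxyls (acid-induced chroman formation) and the 1,5-diene of the chain (Cope rearrangement on strong heating). The difficulties are therefore enantiocontrol at an unfunctionalised carbon, attachment of a branched chain to C3', the most crowded carbon of ring A, and a mild end game. The strategy rests on one feature: C2'' bears the isopropenyl group and is bonded to the benzylic carbon C1'' on C3', so that C1''–C2''–C(CH3)=CH2 is the homoallylic array left when a 2-methylallyl metal attacks an electrophilic C1'' through its γ-carbon. A second useful feature is that ring A without its acyl group is mirror-symmetric about the C3'···C6' axis, so the C1'' electrophile can be drawn from a symmetric resorcinol.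

## Retrosynthetic reasoning

**24 ⇒ 23.** The last operation releases the four phenols by cleaving four methoxymethyl acetal C–O bonds of 23. This acetal is chosen because it directs both ring lithiations of the route, survives base, hydride, radical and organolithium conditions, and leaves under acid mild enough for the alkenes and the enone.

**23 ⇒ 16 + 20.** The C1'–C(=O) bond is cut, giving an aryl anion equivalent from 16 and the acyl donor 20. Ring A of 16 is mirror-symmetric, so its two free positions are equivalent and each is flanked by two oxygen directors; metalation is unambiguous. Ring B arrives with the (E)-enone already in place. Amide 20 goes back by a C=C disconnection to aldehyde 18 and phosphonate 19, and 18 to 17 by removal of two protecting groups.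

**16 ⇒ 15 ⇒ 13.** An oxygen is put back on C1''. This turns C1'' into the carbinol carbon of a carbonyl addition product. The forward direction must remove that oxygen by a path that never makes C2'' reactive, which points to radical cleavage of the C1''–O bond through xanthate 15.

**13 ⇒ 4 + 11.** The C1''–C2'' bond is cut. It is the one bond that joins the ring-bound carbon to the stereocentre, and cutting it gives a stable, non-enolisable aldehyde 4 and an allylboron reagent 11 in which the future isopropenyl group is a transposed double bond. The forward reaction forms the bond, sets C2'' and delivers the whole C10 chain at once. Cutting C3'–C1'' instead would require a β-branched, enantiopure electrophile made separately and an alkylation at the most hindered ring carbon.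

**4 ⇒ 2 ⇒ 1.** The formyl C–C bond is cut back to the aryllithium 3 of the symmetric bis-acetal 2, whose most acidic ring position lies between the two acetal oxygens; 2 comes from 1 by double O-alkylation.

**11 ⇒ 9 ⇒ 8 ⇒ 5 + 6.** The C–B bond is traced to the C–O bond of the (E)-allylic alcohol 9, with 10 as the boron source. Alcohol 9 comes from ester 8 by reduction, and the (E)-trisubstituted alkene of 8 from aldehyde 7 (made in the flask from 5) and the stabilised ylide 6. The E geometry fixed here is what later determines C2''.

## Alternatives that were turned down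

**Alternative 1: ring A built around the chain by a Danheiser benzannulation.** Three ring A bonds (C3'–C4', C4'–C5', C1'–C2') are disconnected.
- Forward key step: the siloxyalkyne A2, already carrying the (S)-lavandulyl group, is heated with 3-methoxycyclobutenone A3. Electrocyclic opening to a vinylketene, [2+2] addition to the ynol ether, 4π opening, 6π closure and tautomerisation give phenol A1, with the chain between a free hydroxyl and a silyloxy group and the methoxy group para to it.
- For it: the substitution pattern follows from the mechanism, the three oxygens arrive differentiated, and no bond has to be made at a crowded ring carbon.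
- Against it: it does nothing for C2''. A2 must be made enantioenriched beforehand, by a separate asymmetric synthesis of a lavandulyl unit and its homologation to an ynol ether, so the route is longer. The thermal cascade also has to run beside a 1,5-diene and two nucleophilic alkenes that can intercept the vinylketene.
- Comparison: differentiated oxygens, its main gain, are not needed when the ring A precursor is symmetric. The chosen route makes the stereocentre and the chain–ring bond in one step from a commercial arene.

**Alternative 2: chalcone by salicylaldehyde–alkyne hydroacylation.** The C(=O)–Cα bond of the enone is disconnected.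
- Forward key step: salicylaldehyde A5 and arylalkyne A6 combine under a monovalent rhodium catalyst with a bisphosphine and a carbonate base. The phenoxide holds the acylrhodium hydride, which adds syn across the alkyne to give the (E)-enone A4.
- For it: it is atom-economic, needs no strong base, uses the C2' hydroxyl as a directing group, and leaves only the ring B phenols to deprotect. On mildness of chalcone formation it is as strong as or stronger than the aryllithium acylation used here.
- Against it: the bond it forms is the easy one. A5 still needs the chain and the stereocentre, so all the chemistry up to 16 plus a formylation and a deprotection comes first. Insertion of a terminal aryl alkyne may give the branched enone, and a rhodium hydride beside two alkenes invites isomerisation.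
- Comparison: it is an end-game variant, not a solution to C2''. The chosen strategy spends its key step on the hard problem.

**Alternative 3: rhodium-catalysed conjugate addition of an isopropenyl group.** The C2''–C(isopropenyl) bond is disconnected.
- Forward key step: isopropenylboronate A9 adds to the (E)-enoate A8 under a hydroxorhodium catalyst with a chiral bisphosphine (Hayashi–Miyaura type) to give ester A7. Reduction to the aldehyde and an isopropylidene Wittig reaction would then give 16.
- For it: C2'' is set directly and catalytically, with no sacrificial stereocentre, no deoxygenation and no tin. About six steps lead from 1 to 16, against eight steps (three of them in a side branch) here. On step economy and on avoiding a stereocentre that is later erased, this alternative is as strong or stronger.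
- Against it: the CH2 of A8 is both benzylic and γ to the ester, so under the warm, basic, aqueous conditions the double bond can move into conjugation with the electron-rich arene and the acceptor is lost. The α-branched alkenylboron A9 transfers slowly and protodeboronates. The prenyl terminus still has to be built afterwards.
- Comparison: the chosen strategy offers in exchange one bond formation that brings the complete chain with both alkenes, an electrophile that can neither enolise nor isomerise, and stereocontrol through a closed chair whose E-to-anti relay is predictable.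

Key step: step 6

Assumption: the (R)-configured 3,3'-bis(2,4,6-triisopropylphenyl) BINOL phosphoric acid is taken to direct the allyl group to the Re face of aldehyde 4, as it does with simple aryl aldehydes; if the hindered substrate reverses the sense, the (S)-catalyst is used and nothing else changes.

## Route

Step 1
Reactants: 1 5-methoxyresorcinol (5-methoxybenzene-1,3-diol)
Product: 2 1-methoxy-3,5-bis(methoxymethoxy)benzene
Conditions: NaH, MOMCl, DMF, 0 °C → rt
Reagents that add atoms: chloromethyl methyl ether (MOMCl), COCCl
Why: Williamson-type O-alkylation of both phenoxides with the α-chloro ether; the two MOM acetals protect the phenols, later direct both ring lithiations and are removed together at the end.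

Step 2
Reactants: 2 1-methoxy-3,5-bis(methoxymethoxy)benzene
Product: 4 4-methoxy-2,6-bis(methoxymethoxy)benzaldehyde, via aryllithium 3 (not isolated)
Conditions: n-BuLi, TMEDA, THF, 0 °C; DMF, 0 °C → rt; aq. NH4Cl
Reagents that add atoms: N,N-dimethylformamide, CN(C)C=O
Why: Directed ortho-metalation removes the ring proton between the two MOM-oxy groups, the most acidic and doubly chelated site; formylation of the aryllithium with DMF gives the symmetric, non-enolisable aldehyde.

Step 3
Reactants: 5 4-methylpent-3-en-1-ol; 6 ethyl 2-(triphenylphosphoranylidene)propanoate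
Product: 8 ethyl (E)-2,6-dimethylhepta-2,5-dienoate, via 4-methylpent-3-enal 7 (not isolated)
Conditions: Dess–Martin periodinane, pyridine, CH2Cl2, 0 °C → rt; then 6, rt
Reagents that add atoms: none
Why: Dess–Martin oxidation gives the β,γ-unsaturated aldehyde 7 under buffered, non-aqueous conditions, and it is consumed in the same flask before it can isomerise into conjugation. The Wittig reaction of the α-methyl stabilised ylide 6 gives the (E)-trisubstituted enoate.

Step 4
Reactants: 8 ethyl (E)-2,6-dimethylhepta-2,5-dienoate
Product: 9 (E)-2,6-dimethylhepta-2,5-dien-1-ol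
Conditions: i-Bu2AlH, CH2Cl2, −78 → 0 °C; aq. potassium sodium tartrate
Reagents that add atoms: none
Why: 1,2-Reduction of the conjugated ester by i-Bu2AlH stops at the allylic alcohol and leaves both alkenes and the E geometry untouched.

Step 5
Reactants: 9 (E)-2,6-dimethylhepta-2,5-dien-1-ol; 10 bis(pinacolato)diboron
Product: 11 2-[(E)-2,6-dimethylhepta-2,5-dien-1-yl]-4,4,5,5-tetramethyl-1,3,2-dioxaborolane
Conditions: [Pd(MeCN)4](BF4)2 (5 mol%), DMSO/MeOH, 50 °C
Reagents that add atoms: none
Why: Palladium-catalysed allylic borylation (Miyaura type) of a primary allylic alcohol: the hydroxyl is activated by the diboron reagent and ionisation of the (E)-alcohol gives the syn-configured (η3-allyl)palladium species. Boron is delivered to the unsubstituted CH2 terminus, so the linear (E)-allylboronate should result.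

Step 6
Reactants: 4 4-methoxy-2,6-bis(methoxymethoxy)benzaldehyde; 11 2-[(E)-2,6-dimethylhepta-2,5-dien-1-yl]-4,4,5,5-tetramethyl-1,3,2-dioxaborolane
Product: 13 (1R,2R)-1-[4-methoxy-2,6-bis(methoxymethoxy)phenyl]-5-methyl-2-(prop-1-en-2-yl)hex-4-en-1-ol, via pinacol borate 12 (not isolated)
Conditions: (R)-3,3'-bis(2,4,6-triisopropylphenyl)-1,1'-binaphthyl-2,2'-diyl hydrogen phosphate (10 mol%), 4 Å MS, toluene, −30 °C → rt; aq. NaHCO3
Reagents that add atoms: none
Why: This is a Brønsted-acid-catalysed carbonyl allylboration through a closed six-membered Zimmerman–Traxler chair: the aldehyde oxygen of 4 binds boron of 11, the γ-carbon (the CH carrying the prenyl CH2) bonds to the formyl carbon and the double bond moves to C(CH3)=CH2, so the branched lavandulyl skeleton forms and no ring is closed. The closest known reaction type is the BINOL-phosphoric-acid-catalysed allyl- and crotylboration of aryl aldehydes with pinacol allylboronates, in which the acid proton hydrogen-bonds to a pinacol oxygen and raises the Lewis acidity of boron while the phosphoryl oxygen contacts the formyl C–H. C1'' is controlled by the catalyst, which shields one enantioface of the bound aldehyde so that attack on the Re face gives the (1R) carbinol. C2'' is controlled by the E geometry of 11: the prenyl CH2 on the γ-carbon and the aryl group of the aldehyde are both equatorial in the chair, which gives the anti (1R,2R) relationship. The step needs γ- over α-regioselectivity (enforced by the cyclic transition state), anti diastereoselectivity (geometric purity of 11) and enantioface selectivity (catalyst); 4 cannot enolise and the MOM acetals tolerate the weak acid in dry toluene. The β-methyl group of 11 raises the nucleophilicity of the allyl unit, which should help against the shielding by the two ortho MOM-oxy groups. Aqueous work-up hydrolyses borate 12 to alcohol 13.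

Step 7
Reactants: 13 (1R,2R)-1-[4-methoxy-2,6-bis(methoxymethoxy)phenyl]-5-methyl-2-(prop-1-en-2-yl)hex-4-en-1-ol
Product: 15 O-{(1R,2R)-1-[4-methoxy-2,6-bis(methoxymethoxy)phenyl]-5-methyl-2-(prop-1-en-2-yl)hex-4-en-1-yl} S-methyl carbonodithioate, via sodium xanthate 14 (not isolated)
Conditions: NaH, THF, 0 °C; CS2; MeI, 0 °C → rt
Reagents that add atoms: carbon disulfide, S=C=S; iodomethane, CI
Why: Xanthate formation: the sodium alkoxide of 13 adds to CS2 and the dithiocarbonate salt 14 is S-methylated; the cold, basic conditions touch neither the MOM ethers nor the two stereocentres.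

Step 8
Reactants: 15 O-{(1R,2R)-1-[4-methoxy-2,6-bis(methoxymethoxy)phenyl]-5-methyl-2-(prop-1-en-2-yl)hex-4-en-1-yl} S-methyl carbonodithioate
Product: 16 5-methoxy-1,3-bis(methoxymethoxy)-2-[(2S)-5-methyl-2-(prop-1-en-2-yl)hex-4-en-1-yl]benzene
Conditions: Bu3SnH, Et3B (cat.), air, toluene, rt
Reagents that add atoms: none
Why: Barton–McCombie deoxygenation: the stannyl radical adds to the thiocarbonyl sulfur, β-scission releases the benzylic C1'' radical, and hydrogen transfer from Bu3SnH gives the CH2 group. C2'' is never a radical centre and keeps its configuration (its descriptor changes from R to S only because the CIP priorities change), and the only cyclisations open to the radical are disfavoured 3-exo or 4-exo modes. Initiation with Et3B and air at room temperature avoids thermal syn-elimination of the xanthate.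

Step 9
Reactants: 17 2,4-dihydroxybenzaldehyde
Product: 18 2,4-bis(methoxymethoxy)benzaldehyde
Conditions: MOMCl, K2CO3, acetone, 0 → 50 °C
Reagents that add atoms: chloromethyl methyl ether (MOMCl), COCCl
Why: O-Alkylation of both phenols (the chelated ortho hydroxyl needs excess reagent and gentle warming) gives ring B the same acid-labile protecting groups as ring A.

Step 10
Reactants: 18 2,4-bis(methoxymethoxy)benzaldehyde; 19 diethyl {2-[methoxy(methyl)amino]-2-oxoethyl}phosphonate
Product: 20 (E)-3-[2,4-bis(methoxymethoxy)phenyl]-N-methoxy-N-methylprop-2-enamide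
Conditions: NaH, THF, 0 °C → rt
Reagents that add atoms: none
Why: Horner–Wadsworth–Emmons olefination with the stabilised anion of 19 gives the (E)-cinnamoyl Weinreb amide; the aryl aldehyde has no α-protons.

Step 11
Reactants: 16 5-methoxy-1,3-bis(methoxymethoxy)-2-[(2S)-5-methyl-2-(prop-1-en-2-yl)hex-4-en-1-yl]benzene; 20 (E)-3-[2,4-bis(methoxymethoxy)phenyl]-N-methoxy-N-methylprop-2-enamide
Product: 23 (E)-3-[2,4-bis(methoxymethoxy)phenyl]-1-{6-methoxy-2,4-bis(methoxymethoxy)-3-[(2S)-5-methyl-2-(prop-1-en-2-yl)hex-4-en-1-yl]phenyl}prop-2-en-1-one, via aryllithium 21 (not isolated), via lithium hemiaminal chelate 22 (not isolated)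
Conditions: n-BuLi, TMEDA, THF, −20 → 0 °C; 20, −78 → 0 °C; aq. NH4Cl
Reagents that add atoms: none
Why: Directed ortho-metalation of 16 occurs at one of the two equivalent ring positions flanked by a MOM-oxy and the methoxy group, so no regiochemical question arises. The aryllithium 21 adds 1,2 to the Weinreb amide (Weinreb ketone synthesis), and the chelated adduct 22 persists until aqueous work-up, which prevents over-addition and keeps the (E)-enone.

Step 12
Reactants: 23 (E)-3-[2,4-bis(methoxymethoxy)phenyl]-1-{6-methoxy-2,4-bis(methoxymethoxy)-3-[(2S)-5-methyl-2-(prop-1-en-2-yl)hex-4-en-1-yl]phenyl}prop-2-en-1-one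
Product: 24 (E)-1-{2,4-dihydroxy-6-methoxy-3-[(2S)-5-methyl-2-(prop-1-en-2-yl)hex-4-en-1-yl]phenyl}-3-(2,4-dihydroxyphenyl)prop-2-en-1-one
Conditions: 3 M aq. HCl, MeOH, rt → 40 °C, dark
Reagents that add atoms: none
Why: Acid-catalysed acetal exchange with methanol removes all four MOM groups as dimethoxymethane. Dilute acid at or slightly above room temperature should spare the two alkenes, the (E)-enone and C2'', and the freed C2' hydroxyl is stabilised by hydrogen bonding to the carbonyl.

## Compound list

1 | 5-methoxyresorcinol | COc1cc(O)cc(O)c1 | starting material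
2 | 1-methoxy-3,5-bis(methoxymethoxy)benzene | COCOc1cc(OC)cc(OCOC)c1 | intermediate
3 | [4-methoxy-2,6-bis(methoxymethoxy)phenyl]lithium | COCOc1cc(OC)cc(OCOC)c1[Li] | intermediate (not isolated)
4 | 4-methoxy-2,6-bis(methoxymethoxy)benzaldehyde | COCOc1cc(OC)cc(OCOC)c1C=O | intermediate
5 | 4-methylpent-3-en-1-ol | CC(C)=CCCO | starting material
6 | ethyl 2-(triphenylphosphoranylidene)propanoate | CCOC(=O)C(C)=P(c1ccccc1)(c1ccccc1)c1ccccc1 | starting material
7 | 4-methylpent-3-enal | CC(C)=CCC=O | intermediate (not isolated)
8 | ethyl (E)-2,6-dimethylhepta-2,5-dienoate | CCOC(=O)/C(C)=C/CC=C(C)C | intermediate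
9 | (E)-2,6-dimethylhepta-2,5-dien-1-ol | OC/C(C)=C/CC=C(C)C | intermediate
10 | bis(pinacolato)diboron | CC1(C)OB(OC1(C)C)B1OC(C)(C)C(C)(C)O1 | starting material
11 | 2-[(E)-2,6-dimethylhepta-2,5-dien-1-yl]-4,4,5,5-tetramethyl-1,3,2-dioxaborolane | CC(C)=CC/C=C(\C)CB1OC(C)(C)C(C)(C)O1 | intermediate
12 | 2-{(1R,2R)-1-[4-methoxy-2,6-bis(methoxymethoxy)phenyl]-5-methyl-2-(prop-1-en-2-yl)hex-4-en-1-yloxy}-4,4,5,5-tetramethyl-1,3,2-dioxaborolane | C=C(C)[C@@H](CC=C(C)C)[C@@H](OB1OC(C)(C)C(C)(C)O1)c1c(OCOC)cc(OC)cc1OCOC | intermediate (not isolated)
13 | (1R,2R)-1-[4-methoxy-2,6-bis(methoxymethoxy)phenyl]-5-methyl-2-(prop-1-en-2-yl)hex-4-en-1-ol | C=C(C)[C@@H](CC=C(C)C)[C@@H](O)c1c(OCOC)cc(OC)cc1OCOC | intermediate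
14 | sodium O-{(1R,2R)-1-[4-methoxy-2,6-bis(methoxymethoxy)phenyl]-5-methyl-2-(prop-1-en-2-yl)hex-4-en-1-yl} carbonodithioate | C=C(C)[C@@H](CC=C(C)C)[C@@H](OC(=S)[S-])c1c(OCOC)cc(OC)cc1OCOC.[Na+] | intermediate (not isolated)
15 | O-{(1R,2R)-1-[4-methoxy-2,6-bis(methoxymethoxy)phenyl]-5-methyl-2-(prop-1-en-2-yl)hex-4-en-1-yl} S-methyl carbonodithioate | C=C(C)[C@@H](CC=C(C)C)[C@@H](OC(=S)SC)c1c(OCOC)cc(OC)cc1OCOC | intermediate
16 | 5-methoxy-1,3-bis(methoxymethoxy)-2-[(2S)-5-methyl-2-(prop-1-en-2-yl)hex-4-en-1-yl]benzene | C=C(C)[C@@H](CC=C(C)C)Cc1c(OCOC)cc(OC)cc1OCOC | intermediate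
17 | 2,4-dihydroxybenzaldehyde | O=Cc1ccc(O)cc1O | starting material
18 | 2,4-bis(methoxymethoxy)benzaldehyde | COCOc1ccc(C=O)c(OCOC)c1 | intermediate
19 | diethyl {2-[methoxy(methyl)amino]-2-oxoethyl}phosphonate | CCOP(=O)(CC(=O)N(C)OC)OCC | starting material
20 | (E)-3-[2,4-bis(methoxymethoxy)phenyl]-N-methoxy-N-methylprop-2-enamide | CON(C)C(=O)/C=C/c1ccc(OCOC)cc1OCOC | intermediate
21 | {6-methoxy-2,4-bis(methoxymethoxy)-3-[(2S)-5-methyl-2-(prop-1-en-2-yl)hex-4-en-1-yl]phenyl}lithium | C=C(C)[C@@H](CC=C(C)C)Cc1c(OCOC)cc(OC)c([Li])c1OCOC | intermediate (not isolated)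
22 | lithium alkoxide of the tetrahedral N-methoxy-N-methyl hemiaminal from 21 and 20 (either configuration at the new carbon) | C=C(C)[C@@H](CC=C(C)C)Cc1c(OCOC)cc(OC)c(C(O[Li])(N(C)OC)/C=C/c2ccc(OCOC)cc2OCOC)c1OCOC | intermediate (not isolated)
23 | (E)-3-[2,4-bis(methoxymethoxy)phenyl]-1-{6-methoxy-2,4-bis(methoxymethoxy)-3-[(2S)-5-methyl-2-(prop-1-en-2-yl)hex-4-en-1-yl]phenyl}prop-2-en-1-one | C=C(C)[C@@H](CC=C(C)C)Cc1c(OCOC)cc(OC)c(C(=O)/C=C/c2ccc(OCOC)cc2OCOC)c1OCOC | intermediate
24 | (E)-1-{2,4-dihydroxy-6-methoxy-3-[(2S)-5-methyl-2-(prop-1-en-2-yl)hex-4-en-1-yl]phenyl}-3-(2,4-dihydroxyphenyl)prop-2-en-1-one | C=C(C)[C@@H](CC=C(C)C)Cc1c(O)cc(OC)c(C(=O)/C=C/c2ccc(O)cc2O)c1O | target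

## Step count and least certain steps

Total step count: 12. Longest linear sequence: 8 steps (steps 3, 4, 5, 6, 7, 8, 11 and 12, from 5).

**Step 6 (key step).** The two ortho MOM-oxy groups twist the formyl group out of the ring plane and crowd the catalyst pocket. The catalysed addition may then become slow, so that an uncatalysed, racemic pathway competes at the temperature needed for conversion and the enantioface selectivity erodes. Any loss of E geometry in 11 would pass directly into the wrong configuration at C2''. Fallback: asymmetry is moved from the catalyst to a stoichiometric chiral diol on boron. Setting out from allylic alcohol 9, palladium-catalysed borylation with B2(OH)4 would give [(E)-2,6-dimethylhepta-2,5-dien-1-yl]boronic acid F1, which is esterified in the same flask with D-(−)-diisopropyl tartrate over 4 Å sieves to the tartrate-modified allylboronate F2. F2 is more Lewis acidic than 11 and should add to aldehyde 4 in toluene at −78 °C without catalyst, through the same chair and, by the usual sense of this reagent class, on the Re face; hydrolysis returns to alcohol 13. The selectivity of such reagents with aryl aldehydes is usually more modest, which is why this is the second choice.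

**Step 8.** The xanthate sits on a benzylic carbon attached to a trioxygenated ring and may ionise. That would lead to O-to-S rearrangement to the unreactive dithiocarbonate, or to loss of the C2'' proton with formation of a conjugated diene and erasure of the stereocentre. Slow hydrogen transfer to the stabilised benzylic radical may also allow dimerisation. Fallback: from alcohol 13, acetylation (Ac2O, pyridine, DMAP) would give the (1R,2R)-benzylic acetate F3, and dissolving-metal cleavage of the benzylic C–O bond (Li, liquid NH3, THF, −78 °C, then NH4Cl) returns to 16. The isolated alkenes, the MOM ethers and the electron-rich ring are expected to survive these conditions, and C2'' is again not involved.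

**Step 11.** Lithiation may be incomplete or diverted to the benzylic or allylic positions, and the doubly ortho-substituted aryllithium may add sluggishly to the electron-rich conjugated amide or in part in a conjugate sense. Fallback: the enone is built by aldol condensation instead. From 16, the aryllithium 21 is quenched with N-methoxy-N-methylacetamide to give the acetophenone 1-{6-methoxy-2,4-bis(methoxymethoxy)-3-[(2S)-5-methyl-2-(prop-1-en-2-yl)hex-4-en-1-yl]phenyl}ethan-1-one F4. Claisen–Schmidt condensation of F4 with aldehyde 18 (KOH, EtOH, rt) returns to the protected chalcone 23.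

**Step 12.** Protonation of the chain alkenes may lead to ring closure by the C2' or C4' hydroxyl (chroman formation) or to addition of methanol. The freed C2' hydroxyl may add to the enone (flavanone formation), and the ring B ortho hydroxyl may cyclise if light isomerises the enone. Fallback: the acetals are exchanged for silyl groups under non-protic conditions. From 23, TMSOTf and 2,2'-bipyridyl in MeCN at 0 °C would convert the four aryl MOM ethers into the tetrakis(trimethylsilyl) ether F5, and brief treatment of F5 with water at neutral pH returns to the target 24 without any strong Brønsted acid being present.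

## Further compounds

F1 | step 6 | [(E)-2,6-dimethylhepta-2,5-dien-1-yl]boronic acid | CC(C)=CC/C=C(\C)CB(O)O
F2 | step 6 | diisopropyl (4S,5S)-2-[(E)-2,6-dimethylhepta-2,5-dien-1-yl]-1,3,2-dioxaborolane-4,5-dicarboxylate | CC(C)=CC/C=C(\C)CB1O[C@H](C(=O)OC(C)C)[C@@H](C(=O)OC(C)C)O1
F3 | step 8 | (1R,2R)-1-[4-methoxy-2,6-bis(methoxymethoxy)phenyl]-5-methyl-2-(prop-1-en-2-yl)hex-4-en-1-yl acetate | C=C(C)[C@@H](CC=C(C)C)[C@@H](OC(C)=O)c1c(OCOC)cc(OC)cc1OCOC
F4 | step 11 | 1-{6-methoxy-2,4-bis(methoxymethoxy)-3-[(2S)-5-methyl-2-(prop-1-en-2-yl)hex-4-en-1-yl]phenyl}ethan-1-one | C=C(C)[C@@H](CC=C(C)C)Cc1c(OCOC)cc(OC)c(C(C)=O)c1OCOC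
F5 | step 12 | (E)-3-[2,4-bis(trimethylsilyloxy)phenyl]-1-{6-methoxy-3-[(2S)-5-methyl-2-(prop-1-en-2-yl)hex-4-en-1-yl]-2,4-bis(trimethylsilyloxy)phenyl}prop-2-en-1-one | C=C(C)[C@@H](CC=C(C)C)Cc1c(O[Si](C)(C)C)cc(OC)c(C(=O)/C=C/c2ccc(O[Si](C)(C)C)cc2O[Si](C)(C)C)c1O[Si](C)(C)C
A1 | alternative 1 | 5-methoxy-2-[(2S)-5-methyl-2-(prop-1-en-2-yl)hex-4-en-1-yl]-3-[(triisopropylsilyl)oxy]phenol | C=C(C)[C@@H](CC=C(C)C)Cc1c(O)cc(OC)cc1O[Si](C(C)C)(C(C)C)C(C)C
A2 | alternative 1 | triisopropyl{[(4S)-7-methyl-4-(prop-1-en-2-yl)oct-6-en-1-yn-1-yl]oxy}silane | C=C(C)[C@@H](CC=C(C)C)CC#CO[Si](C(C)C)(C(C)C)C(C)C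
A3 | alternative 1 | 3-methoxycyclobut-2-en-1-one | COC1=CC(=O)C1
A4 | alternative 2 | (E)-3-[2,4-bis(methoxymethoxy)phenyl]-1-{2,4-dihydroxy-6-methoxy-3-[(2S)-5-methyl-2-(prop-1-en-2-yl)hex-4-en-1-yl]phenyl}prop-2-en-1-one | C=C(C)[C@@H](CC=C(C)C)Cc1c(O)cc(OC)c(C(=O)/C=C/c2ccc(OCOC)cc2OCOC)c1O
A5 | alternative 2 | 2,4-dihydroxy-6-methoxy-3-[(2S)-5-methyl-2-(prop-1-en-2-yl)hex-4-en-1-yl]benzaldehyde | C=C(C)[C@@H](CC=C(C)C)Cc1c(O)cc(OC)c(C=O)c1O
A6 | alternative 2 | 1-ethynyl-2,4-bis(methoxymethoxy)benzene | C#Cc1ccc(OCOC)cc1OCOC
A7 | alternative 3 | methyl (3R)-3-{[4-methoxy-2,6-bis(methoxymethoxy)phenyl]methyl}-4-methylpent-4-enoate | C=C(C)[C@@H](CC(=O)OC)Cc1c(OCOC)cc(OC)cc1OCOC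
A8 | alternative 3 | methyl (E)-4-[4-methoxy-2,6-bis(methoxymethoxy)phenyl]but-2-enoate | COC(=O)/C=C/Cc1c(OCOC)cc(OC)cc1OCOC
A9 | alternative 3 | 4,4,5,5-tetramethyl-2-(prop-1-en-2-yl)-1,3,2-dioxaborolane | C=C(C)B1OC(C)(C)C(C)(C)O1
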